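**Plan**

- Retrosynthesis: the two benzyl ethers and the hydrogens at C3/C4 are removed first, leading back to a 6,8-bis(benzyloxy)isocoumarin. Its pyranone ring (ring B) is then cut at C4a–C4 and O2–C3, giving 2,4-bis(benzyloxy)benzoic acid (ring A) and a keto sulfoxonium ylide that carries C4, C3 and the whole side chain.
- Enabling feature: in the isochroman-1-one core C8 bears oxygen, so C4a is the only hydrogen-bearing position ortho to the carboxyl-bearing carbon C8a. A carboxylate-directed metalation can occur nowhere else, and the C4–C3 unit can be annulated directly onto the acid.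
- The ylide is cut at C3–C4 (methyl ester plus dimethylsulfoxonium methylide) and the chain at C8′–C9′ (Grignard opening of (S)-propylene oxide; primed locants = side chain, C1′ on C3). C3 is the internal alkene carbon of 10-bromo-1-decene after oxidative cleavage.
- Forward order: chain assembly (epoxide opening, O-methylation, ozonolysis to the ester, ylide formation), then ring B is built on ring A in one operation, then C3=C4 hydrogenation and debenzylation.
- Stereochemistry: C10′ (S) comes from (S)-propylene oxide, whose C–O bond is never broken. C3 (R) is set by a catalyst-controlled enantioselective hydrogenation of the isocoumarin.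

Key step: step 6

Assumption: the ligand series of the hydrogenation catalyst in step 7 is the one that gives (R)-3-alkyl-3,4-dihydroisocoumarins; since O2 > C4 > C1′ holds for any 3-alkyl group, the descriptor transfers unchanged to the target. SINpEt = 1,3-bis[1-(1-naphthyl)ethyl]imidazolidin-2-ylidene; DPEN = 1,2-diphenylethane-1,2-diamine.

**Route**

Step 1
Reactants: 1 2,4-dihydroxybenzoic acid
Product: 3 2,4-bis(benzyloxy)benzoic acid, via benzyl 2,4-bis(benzyloxy)benzoate 2 (not isolated)
Conditions: BnBr (3.3 equiv), K2CO3, DMF, 60 °C; aqueous work-up, crude ester taken on; KOH, THF/MeOH/H2O, 65 °C; then HCl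
Reagents that add atoms: benzyl bromide, BrCc1ccccc1; potassium hydroxide, [K+].[OH-]
Why: Williamson O-benzylation of the carboxylate and both phenoxides (the hydrogen-bonded 2-OH needs the excess reagent and warming) is followed by saponification of the benzyl ester, which hydroxide cleaves while the aryl benzyl ethers are inert to base.

Step 2
Reactants: 4 10-bromo-1-decene; 5 (S)-propylene oxide [(2S)-2-methyloxirane]
Product: 7 (2S)-tridec-12-en-2-ol, via dec-9-en-1-ylmagnesium bromide 6 (not isolated)
Conditions: Mg, THF, 40 °C; then CuI (10 mol %), 5, THF, −30 → 0 °C; NH4Cl aq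
Reagents that add atoms: none
Why: Copper-catalysed SN2 opening of the terminal epoxide by the Grignard reagent takes place at the unsubstituted CH2, so the C–O bond of the stereocentre is not broken and the (S) configuration of 5 is carried unchanged into the carbinol carbon of 7.

Step 3
Reactants: 7 (2S)-tridec-12-en-2-ol
Product: 8 (12S)-12-methoxytridec-1-ene
Conditions: NaH, MeI, THF, 0 °C → rt
Reagents that add atoms: iodomethane, CI
Why: Williamson etherification of the sodium alkoxide with iodomethane makes the O–CH3 bond without touching the C–O bond of the stereocentre or the terminal alkene.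

Step 4
Reactants: 8 (12S)-12-methoxytridec-1-ene
Product: 10 methyl (11S)-11-methoxydodecanoate, via (11S)-1,11-dimethoxydodecyl hydroperoxide 9 (not isolated)
Conditions: O3, NaOH (2.5 M in MeOH), CH2Cl2, −78 °C, ozone stopped at the first persistent colour; then H2O, warm to rt
Reagents that add atoms: ozone, [O-][O+]=O; methanol, CO
Why: Ozonolysis in methanolic NaOH traps the carbonyl oxide as the α-methoxy hydroperoxide 9, which base dehydrates to the methyl ester, while any aldehyde from the other fragmentation mode should converge on the same ester through its hemiacetal; the secondary methyl ether and the remote stereocentre should be inert at −78 °C.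

Step 5
Reactants: 10 methyl (11S)-11-methoxydodecanoate; 11 trimethylsulfoxonium iodide
Product: 13 (12S)-1-[dimethyl(oxo)-λ6-sulfanylidene]-12-methoxytridecan-2-one, via dimethylsulfoxonium methylide 12 (not isolated)
Conditions: 11 (3 equiv), KOtBu (3 equiv), THF, reflux; then 10, THF, reflux
Reagents that add atoms: none
Why: Claisen-type acylation of the Corey–Chaykovsky ylide by the methyl ester gives the carbonyl-stabilised sulfoxonium ylide, whose low basicity drives the equilibrium forward (excess methylide and liberated methoxide take up the proton); the stereocentre lies far from the carbonyl group and cannot epimerise.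

Step 6
Reactants: 3 2,4-bis(benzyloxy)benzoic acid; 13 (12S)-1-[dimethyl(oxo)-λ6-sulfanylidene]-12-methoxytridecan-2-one (1.5 equiv)
Product: 15 6,8-bis(benzyloxy)-3-[(10S)-10-methoxyundecyl]-1H-isochromen-1-one, via 2,4-bis(benzyloxy)-6-[(12S)-12-methoxy-2-oxotridecyl]benzoic acid 14 (not isolated)
Conditions: [Cp*RhCl2]2 (2.5 mol %), AgSbF6 (10 mol %), NaOAc (30 mol %), HFIP, 60 °C, sealed vessel; then TsOH·H2O (0.5 equiv), 60 °C
Reagents that add atoms: none
Why: Acetate-assisted concerted metalation–deprotonation of the rhodium carboxylate of 3 at its only free ortho C–H gives a five-membered rhodacycle of trivalent rhodium; the ylide carbon of 13 binds, DMSO departs to leave a rhodium carbene, and migratory insertion followed by protodemetalation forms C4a–C4 and releases keto acid 14 with the metal staying trivalent throughout. The carboxyl oxygen then adds to the ketone carbonyl (6-exo-trig) and the hemiketal loses water under the acidic finish to give the endocyclic C3=C4 enol lactone, which forms O2–C3 and closes ring B. The closest known reaction type is the Cp*Rh-catalysed C–H acylmethylation and annulation of benzoic acids with keto sulfoxonium ylides to 3-substituted isocoumarins. No stereocentre is formed, and the methoxy-bearing centre of the chain lies far from any acidifying group and is carried through unchanged. The step needs site selectivity for a single ortho C–H and chemoselectivity for C-alkylation over O-alkylation of the acid: the 2-benzyloxy group occupies the second ortho position (and, as C8–OBn of the product, blocks a second lactone-directed metalation), while acetate keeps the acid on rhodium as carboxylate.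

Step 7
Reactants: 15 6,8-bis(benzyloxy)-3-[(10S)-10-methoxyundecyl]-1H-isochromen-1-one
Product: 16 (3R)-6,8-bis(benzyloxy)-3-[(10S)-10-methoxyundecyl]-3,4-dihydro-1H-isochromen-1-one
Conditions: Ru–NHC–diamine catalyst (5 mol %) made from [Ru(cod)(2-methylallyl)2], SINpEt·HBF4, KOtBu and DPEN (ligand enantiomers of the series giving 3R), NaOtBu (15 mol %), H2 (50 bar), toluene, 25 °C
Reagents that add atoms: none
Why: Catalytic asymmetric hydrogenation of the trisubstituted enol-lactone double bond is established for 3-alkyl isocoumarins with ruthenium–NHC–diamine catalysts; the new C3 stereocentre is set by the catalyst, whose chiral pocket selects the face of C3=C4 that receives hydrogen, while the distant C10′ centre exerts no influence and the benzyl ethers, arene rings and lactone should not be reduced at room temperature.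

Step 8
Reactants: 16 (3R)-6,8-bis(benzyloxy)-3-[(10S)-10-methoxyundecyl]-3,4-dihydro-1H-isochromen-1-one
Product: 17 (3R)-6,8-dihydroxy-3-[(10S)-10-methoxyundecyl]-3,4-dihydro-1H-isochromen-1-one
Conditions: H2 (1 atm), 10% Pd/C, EtOAc, rt
Reagents that add atoms: none
Why: Heterogeneous hydrogenolysis cleaves the two aryl benzyl ethers; the lactone C3–O2 bond is homobenzylic and the aliphatic methyl ether is not activated, so neither should be cleaved and both stereocentres are retained.

**Compound list**

1 | 2,4-dihydroxybenzoic acid | O=C(O)c1ccc(O)cc1O | starting material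
2 | benzyl 2,4-bis(benzyloxy)benzoate | O=C(OCc1ccccc1)c1ccc(OCc2ccccc2)cc1OCc1ccccc1 | intermediate (not isolated)
3 | 2,4-bis(benzyloxy)benzoic acid | O=C(O)c1ccc(OCc2ccccc2)cc1OCc1ccccc1 | intermediate
4 | 10-bromo-1-decene | BrCCCCCCCCC=C | starting material
5 | (S)-propylene oxide | C[C@H]1CO1 | starting material
6 | dec-9-en-1-ylmagnesium bromide | C=CCCCCCCCC[Mg]Br | intermediate (not isolated)
7 | (2S)-tridec-12-en-2-ol | C[C@H](O)CCCCCCCCCC=C | intermediate
8 | (12S)-12-methoxytridec-1-ene | CO[C@@H](C)CCCCCCCCCC=C | intermediate
9 | (11S)-1,11-dimethoxydodecyl hydroperoxide (C1 epimers) | CO[C@@H](C)CCCCCCCCCC(OC)OO | intermediate (not isolated)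
10 | methyl (11S)-11-methoxydodecanoate | CO[C@@H](C)CCCCCCCCCC(=O)OC | intermediate
11 | trimethylsulfoxonium iodide | C[S+](C)(C)=O.[I-] | starting material
12 | dimethylsulfoxonium methylide | C[S+](C)(=O)[CH2-] | intermediate (not isolated)
13 | (12S)-1-[dimethyl(oxo)-λ6-sulfanylidene]-12-methoxytridecan-2-one | CO[C@@H](C)CCCCCCCCCC(=O)C=S(C)(C)=O | intermediate
14 | 2,4-bis(benzyloxy)-6-[(12S)-12-methoxy-2-oxotridecyl]benzoic acid | CO[C@@H](C)CCCCCCCCCC(=O)Cc1cc(OCc2ccccc2)cc(OCc2ccccc2)c1C(=O)O | intermediate (not isolated)
15 | 6,8-bis(benzyloxy)-3-[(10S)-10-methoxyundecyl]-1H-isochromen-1-one | CO[C@@H](C)CCCCCCCCCC1=Cc2cc(OCc3ccccc3)cc(OCc3ccccc3)c2C(=O)O1 | intermediate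
16 | (3R)-6,8-bis(benzyloxy)-3-[(10S)-10-methoxyundecyl]-3,4-dihydro-1H-isochromen-1-one | CO[C@@H](C)CCCCCCCCC[C@@H]1Cc2cc(OCc3ccccc3)cc(OCc3ccccc3)c2C(=O)O1 | intermediate
17 | (3R)-6,8-dihydroxy-3-[(10S)-10-methoxyundecyl]-3,4-dihydro-1H-isochromen-1-one | CO[C@@H](C)CCCCCCCCC[C@@H]1Cc2cc(O)cc(O)c2C(=O)O1 | target

**Step count and risks**

Total steps: 8. Longest linear sequence: 7 steps (steps 2, 3, 4, 5, 6, 7, 8, from 4 and 5 to 17).

Steps most likely to fail: step 6, step 7, step 5.

Step 6. O-alkylation of the carboxylic acid by the protonated ylide may outrun C–H metalation, the electron-rich ortho-alkoxy benzoate may metalate slowly or lose CO2, and cyclodehydration may stall at the open keto acid. The fallback avoids C–H activation and sets out from ester 10. Commercial methyl orsellinate would be benzylated (BnBr, K2CO3, DMF) to methyl 2,4-bis(benzyloxy)-6-methylbenzoate F1. Lateral lithiation of its benzylic methyl group (LDA, 2.2 equiv, THF, −78 °C) and Claisen-type acylation of the anion with 10 should give methyl 2,4-bis(benzyloxy)-6-[(12S)-12-methoxy-2-oxotridecyl]benzoate F2. LiOH in THF/H2O would then give keto acid 14, and TsOH·H2O in toluene at 80 °C would cyclodehydrate it, so the fallback comes back to the route at 15.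

Step 7. Facial discrimination may be insufficient for the long, flexible 3-alkyl group, the catalyst may be inhibited by the two benzyloxy groups, or arene reduction may start under pressure. The fallback moves the stereo-defining event from the alkene to a ketone and sets out from 15. KOH in EtOH/H2O would open the enol lactone to keto acid 14, isolated this time by cold acidification. A ketoreductase chosen from a commercial panel for the (R)-alcohol (NADP+, iPrOH, phosphate buffer pH 7, DMSO co-solvent, 30 °C) should reduce it to 2,4-bis(benzyloxy)-6-[(2R,12S)-2-hydroxy-12-methoxytridecyl]benzoic acid F3. Acid-catalysed lactonisation (TsOH·H2O cat., CH2Cl2, rt) proceeds with retention at the carbinol carbon, so the fallback comes back at 16.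

Step 5. Enolisation of the aliphatic ester by the basic methylide may compete with acylation and leave the conversion incomplete. The fallback uses a non-enolising, faster electrophile and sets out from 10. LiOH in THF/H2O would give (11S)-11-methoxydodecanoic acid F4, and oxalyl chloride with catalytic DMF in CH2Cl2 would give (11S)-11-methoxydodecanoyl chloride F5. Adding F5 to methylide 12 (3 equiv, THF, 0 °C) should acylate the ylide, a second equivalent taking up the proton, so the fallback comes back at 13.

Further compounds
F1 | step 6 | methyl 2,4-bis(benzyloxy)-6-methylbenzoate | COC(=O)c1c(C)cc(OCc2ccccc2)cc1OCc1ccccc1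
F2 | step 6 | methyl 2,4-bis(benzyloxy)-6-[(12S)-12-methoxy-2-oxotridecyl]benzoate | CO[C@@H](C)CCCCCCCCCC(=O)Cc1cc(OCc2ccccc2)cc(OCc2ccccc2)c1C(=O)OC
F3 | step 7 | 2,4-bis(benzyloxy)-6-[(2R,12S)-2-hydroxy-12-methoxytridecyl]benzoic acid | CO[C@@H](C)CCCCCCCCC[C@@H](O)Cc1cc(OCc2ccccc2)cc(OCc2ccccc2)c1C(=O)O
F4 | step 5 | (11S)-11-methoxydodecanoic acid | CO[C@@H](C)CCCCCCCCCC(=O)O
F5 | step 5 | (11S)-11-methoxydodecanoyl chloride | CO[C@@H](C)CCCCCCCCCC(=O)Cl
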